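**Strategy.** Ring A of the 2,3-dihydrobenzofuran carries O1 (on C7a) and the C7 oxygen on neighbouring carbons and the benzofuranyl group at C5. This is the pattern a 2,4-disubstituted furan delivers when it is isomerised onto a tethered ynol ether. The route therefore disconnects C3a–C7a and C6–C7: one gold-catalysed furan-yne cascade closes the dihydrofuran ring and ring A together and moves the furan oxygen to C7. Its precursor is a 4-(benzofuran-2-yl)furan whose C2 carries the chain ArCH(OC≡CH)–CH(CH2OTIPS), both stereocentres set beforehand by an Evans syn-aldol. Triisopropylsilyl ethers replace smaller silyl groups so that no silyl shift can occur during ynol ether formation.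

Key step: step 13

Remark on the chemistry: a syn-aldol pair on the tether corresponds to the 2,3-trans ring, because no bond at either stereocentre is made or broken in the cyclisation. Abbreviations: TIPS = triisopropylsilyl; Ar = 4-(benzyloxy)-3-methoxyphenyl; BF = 7-methoxy-5-[3-(triisopropylsilyloxy)propyl]-1-benzofuran-2-yl. Ring numbering follows 2,3-dihydro-1-benzofuran (O1, C2, C3, C3a, C4–C7, C7a).

**Step 1**
Reactants: 1 4-bromofuran-2-carbaldehyde; 2 ethynyltrimethylsilane
Product: 3 4-[(trimethylsilyl)ethynyl]furan-2-carbaldehyde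
Conditions: PdCl2(PPh3)2 (3 mol %), CuI (5 mol %), Et3N, THF, 60 °C, sealed vessel
Reagents that add atoms: none
Why: Sonogashira coupling, in which the 2-formyl group makes the furyl bromide a willing partner for oxidative addition to zerovalent palladium and the silyl cap keeps the alkyne from homocoupling or reacting twice.

**Step 2**
Reactants: 4 eugenol
Product: 6 4-(3-hydroxypropyl)-2-methoxyphenol (dihydroconiferyl alcohol), via bis-borane adduct 5 (not isolated)
Conditions: 9-BBN (2.2 equiv), THF, 0 °C → rt; then NaOH, H2O2, H2O, 0 °C → rt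
Reagents that add atoms: hydrogen peroxide, OO
Why: Brown hydroboration–oxidation, in which bulky 9-BBN places boron on the terminal carbon of the allyl group (the phenol is only masked as a borinate that the basic work-up hydrolyses) and alkaline peroxide replaces boron by hydroxyl.

**Step 3**
Reactants: 6 4-(3-hydroxypropyl)-2-methoxyphenol
Product: 7 4-(3-hydroxypropyl)-2-iodo-6-methoxyphenol
Conditions: I2 (1.05 equiv), NaHCO3, THF/H2O, 0 °C → rt
Reagents that add atoms: iodine, II
Why: Electrophilic aromatic iodination of the phenoxide, which has its para position blocked by the side chain and one ortho position by methoxy, so iodine should enter the only free position ortho to the hydroxyl.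

**Step 4**
Reactants: 3 4-[(trimethylsilyl)ethynyl]furan-2-carbaldehyde; 7 4-(3-hydroxypropyl)-2-iodo-6-methoxyphenol
Product: 10 4-[5-(3-hydroxypropyl)-7-methoxy-1-benzofuran-2-yl]furan-2-carbaldehyde, via 4-ethynylfuran-2-carbaldehyde 8 (not isolated), via alkynylphenol 9 (not isolated)
Conditions: PdCl2(PPh3)2 (3 mol %), CuI (6 mol %), CsF (2 equiv), Et3N, DMF, 70 °C
Reagents that add atoms: none
Why: Fluoride-triggered desilylation, Sonogashira coupling and 5-endo-dig heteroannulation (Castro–Stephens-type benzofuran synthesis) in one pot, the phenoxide adding across the electron-poor aryl alkyne as soon as it is formed, which is the standard entry to 2-arylbenzofurans from o-iodophenols.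

**Step 5**
Reactants: 10 4-[5-(3-hydroxypropyl)-7-methoxy-1-benzofuran-2-yl]furan-2-carbaldehyde
Product: 11 4-BF-furan-2-carbaldehyde (TIPS ether of 10)
Conditions: TIPSCl, imidazole, DMF, rt
Reagents that add atoms: chlorotriisopropylsilane, CC(C)[Si](Cl)(C(C)C)C(C)C
Why: Imidazole-promoted silylation of the only hydroxyl group, with TIPS chosen because it should survive the hot hydroxide of step 7 and the organolithium of step 12.

**Step 6**
Reactants: 11 4-BF-furan-2-carbaldehyde; 12 p-toluenesulfonylmethyl isocyanide (TosMIC)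
Product: 14 2-(4-BF-furan-2-yl)acetonitrile, via tosylvinyl formamide 13 (not isolated)
Conditions: t-BuOK (2.4 equiv), DME, −40 °C; then MeOH, reflux
Reagents that add atoms: none
Why: Van Leusen reductive cyanation, in which the TosMIC anion adds to the non-enolisable aldehyde, the oxazoline opens to the tosylvinyl formamide, and methanolysis expels methyl formate and sulfinate to leave the nitrile with one more carbon.

**Step 7**
Reactants: 14 2-(4-BF-furan-2-yl)acetonitrile
Product: 15 2-(4-BF-furan-2-yl)acetic acid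
Conditions: KOH, EtOH/H2O, reflux; then 1 M HCl, 0 °C, to pH 3
Reagents that add atoms: potassium hydroxide, [K+].[OH-]; water, O
Why: Alkaline nitrile hydrolysis through the primary amide, under which furan, benzofuran and the primary TIPS ether are stable.

**Step 8**
Reactants: 15 2-(4-BF-furan-2-yl)acetic acid; 16 (4S)-4-benzyl-1,3-oxazolidin-2-one
Product: 18 (4S)-4-benzyl-3-[2-(4-BF-furan-2-yl)acetyl]-1,3-oxazolidin-2-one, via mixed pivalic anhydride 17 (not isolated)
Conditions: t-BuCOCl, Et3N, THF, −20 °C; then LiCl, 16, −20 °C → rt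
Reagents that add atoms: none
Why: N-acylation of the Evans auxiliary through a mixed pivalic anhydride, the oxazolidinone attacking the less hindered arylacetyl carbonyl while the stereocentre of 16 is untouched.

**Step 9**
Reactants: 18 (4S)-4-benzyl-3-[2-(4-BF-furan-2-yl)acetyl]-1,3-oxazolidin-2-one; 19 4-(benzyloxy)-3-methoxybenzaldehyde
Product: 22 (4S)-4-benzyl-3-[(2R,3S)-3-Ar-2-(4-BF-furan-2-yl)-3-hydroxypropanoyl]-1,3-oxazolidin-2-one, via boron enolate 20 (not isolated), via boron aldolate 21 (not isolated)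
Conditions: Bu2BOTf (1.2 equiv), i-Pr2NEt (1.4 equiv), CH2Cl2, −78 → 0 °C; then 19, −78 → 0 °C; then pH 7 buffer, MeOH, H2O2, 0 °C
Reagents that add atoms: none
Why: Evans boron syn-aldol reaction, in which soft enolisation gives the (Z)-enolate and a closed Zimmerman–Traxler chair delivers the aldehyde to the face remote from the benzyl group of the (S)-auxiliary, setting C2 (R) and C3 (S) as the syn pair that corresponds to the 2,3-trans ring of the target.

**Step 10**
Reactants: 22 aldol adduct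
Product: 23 (1S,2R)-1-Ar-2-(4-BF-furan-2-yl)propane-1,3-diol
Conditions: LiBH4, H2O (1 equiv), Et2O/THF, 0 °C
Reagents that add atoms: none
Why: Reductive cleavage of the N-acyl oxazolidinone by hydride attack at the exocyclic carbonyl, fast enough at 0 °C to avoid retro-aldol or epimerisation of the α-furyl centre, so both stereocentres are carried over.

**Step 11**
Reactants: 23 (1S,2R)-1-Ar-2-(4-BF-furan-2-yl)propane-1,3-diol
Product: 24 (1S,2R)-1-Ar-2-(4-BF-furan-2-yl)-3-(triisopropylsilyloxy)propan-1-ol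
Conditions: TIPSCl (1.1 equiv), imidazole, CH2Cl2, 0 °C → rt
Reagents that add atoms: chlorotriisopropylsilane, CC(C)[Si](Cl)(C(C)C)C(C)C
Why: Sterically controlled silylation, in which TIPSCl takes the primary hydroxyl and leaves the hindered benzylic one, and TIPS (unlike smaller silyl groups) should not migrate to the neighbouring alkoxide generated in step 12.

**Step 12**
Reactants: 24 (1S,2R)-1-Ar-2-(4-BF-furan-2-yl)-3-(triisopropylsilyloxy)propan-1-ol; 25 trichloroethylene
Product: 29 2-[(1S,2R)-1-Ar-1-(ethynyloxy)-3-(triisopropylsilyloxy)propan-2-yl]-4-BF-furan, via dichlorovinyl ether 26 (not isolated), via chloroethynyl ether 27 (not isolated), via lithium alkynyl ether 28 (not isolated)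
Conditions: KH, THF, 0 °C; 25, −50 °C → rt; then n-BuLi (2.5 equiv), −78 → −40 °C; MeOH, −78 °C; cold work-up, used at once
Reagents that add atoms: none
Why: Alkoxide/trichloroethylene alkynyl ether synthesis, in which the potassium alkoxide adds to dichloroacetylene formed in situ from 25, n-BuLi then effects dehydrochlorination and chlorine–lithium exchange, and methanol protonates the lithium alkynyl ether, the C–O bond at the benzylic stereocentre never being broken so that its configuration is kept.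

**Step 13**
Reactants: 29 2-[(1S,2R)-1-Ar-1-(ethynyloxy)-3-(triisopropylsilyloxy)propan-2-yl]-4-BF-furan
Product: 32 (2S,3R)-2-Ar-5-BF-3-[(triisopropylsilyloxy)methyl]-2,3-dihydro-1-benzofuran-7-ol, via oxepine 30 (not isolated), via arene oxide 31 (not isolated)
Conditions: (Ph3P)AuNTf2 (2 mol %), 4 Å MS, CH2Cl2, −20 → 0 °C
Reagents that add atoms: none
Why: π-Activation of the terminal ynol ether by cationic monovalent gold makes its oxygen-bearing carbon electrophilic, and the tethered furan attacks it through the substituted C2 in a 5-exo-dig closure that forms the dihydrofuran ring (new C3a–C7a bond) and a cyclopropyl gold carbenoid across furan C2–C3. This species opens to a gold-carbene dienone, the carbonyl oxygen attacks the carbene carbon and gold is lost to give oxepine 30, whose disrotatory 6π electrocyclisation to arene oxide 31 closes ring A (new C6–C7 bond); the epoxide then opens towards the O1-stabilised cation, and a hydride shift and tautomerisation leave the hydroxyl on C7. The closest known reaction is the gold-catalysed furan-yne phenol synthesis, which has been run with alkynyl-ether tethers to give 7-hydroxy-2,3-dihydrobenzofurans. No stereocentre is created: C2 and C3 lie on the tether, take part in no bond that is made or broken, and keep the syn-aldol configuration that maps onto the 2,3-trans ring. The step needs regioselectivity (attack at the alkyne carbon bearing oxygen, so that the old furan oxygen ends on C7 and the furan C4 substituent on C5), secured by the ynol ether polarisation and the two-carbon tether, and chemoselectivity for the furan over the dialkoxyphenyl ring, the benzofuran and ionisation or [3,3] shift of the benzylic ether, secured by the higher nucleophilicity of the furan α-carbon and by working at or below 0 °C over molecular sieves.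

**Step 14**
Reactants: 32 (2S,3R)-2-Ar-5-BF-3-[(triisopropylsilyloxy)methyl]-2,3-dihydro-1-benzofuran-7-ol
Product: 33 (2S,3R)-2-Ar-5-BF-7-methoxy-3-[(triisopropylsilyloxy)methyl]-2,3-dihydro-1-benzofuran
Conditions: MeI, K2CO3, acetone, rt
Reagents that add atoms: iodomethane, CI
Why: Williamson ether synthesis on the only acidic hydroxyl (the C7 phenol), with silyl and benzyl ethers inert to K2CO3 and MeI.

**Step 15**
Reactants: 33 (2S,3R)-2-Ar-5-BF-7-methoxy-3-[(triisopropylsilyloxy)methyl]-2,3-dihydro-1-benzofuran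
Product: 34 [(2S,3R)-2-Ar-5-[5-(3-hydroxypropyl)-7-methoxy-1-benzofuran-2-yl]-7-methoxy-2,3-dihydro-1-benzofuran-3-yl]methanol
Conditions: Bu4NF (TBAF), THF, 0 °C → rt
Reagents that add atoms: none
Why: Fluoride-induced desilylation driven by Si–F bond formation frees both primary alcohols while the aryl benzyl ether and the ring system are untouched.

**Step 16**
Reactants: 34 O-benzyl diol
Product: 35 4-[(2S,3R)-3-(hydroxymethyl)-5-[5-(3-hydroxypropyl)-7-methoxy-1-benzofuran-2-yl]-7-methoxy-2,3-dihydro-1-benzofuran-2-yl]-2-methoxyphenol (target)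
Conditions: H2 (1 atm), Pd/C (10 %), EtOAc/EtOH, rt, stopped when 34 is consumed
Reagents that add atoms: none
Why: Catalytic hydrogenolysis of the aryl benzyl ether, which at 1 atm and room temperature should be much faster than cleavage of the cyclic benzylic C2–O1 bond or saturation of the benzofuran.

**Compound list**

1 | 4-bromofuran-2-carbaldehyde | O=Cc1cc(Br)co1 | starting material
2 | ethynyltrimethylsilane | C#C[Si](C)(C)C | starting material
3 | 4-[(trimethylsilyl)ethynyl]furan-2-carbaldehyde | O=Cc1cc(C#C[Si](C)(C)C)co1 | intermediate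
4 | eugenol (4-allyl-2-methoxyphenol) | C=CCc1ccc(O)c(OC)c1 | starting material
5 | 9-{3-[4-(9-borabicyclo[3.3.1]nonan-9-yloxy)-3-methoxyphenyl]propyl}-9-borabicyclo[3.3.1]nonane | COc1cc(CCCB2C3CCCC2CCC3)ccc1OB1C2CCCC1CCC2 | intermediate
6 | 4-(3-hydroxypropyl)-2-methoxyphenol (dihydroconiferyl alcohol) | COc1cc(CCCO)ccc1O | intermediate
7 | 4-(3-hydroxypropyl)-2-iodo-6-methoxyphenol | COc1cc(CCCO)cc(I)c1O | intermediate
8 | 4-ethynylfuran-2-carbaldehyde | O=Cc1cc(C#C)co1 | intermediate
9 | 4-{[2-hydroxy-5-(3-hydroxypropyl)-3-methoxyphenyl]ethynyl}furan-2-carbaldehyde | COc1cc(CCCO)cc(C#Cc2coc(C=O)c2)c1O | intermediate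
10 | 4-[5-(3-hydroxypropyl)-7-methoxy-1-benzofuran-2-yl]furan-2-carbaldehyde | O=Cc1cc(-c2cc3cc(CCCO)cc(OC)c3o2)co1 | intermediate
11 | 4-{7-methoxy-5-[3-(triisopropylsilyloxy)propyl]-1-benzofuran-2-yl}furan-2-carbaldehyde | O=Cc1cc(-c2cc3cc(CCCO[Si](C(C)C)(C(C)C)C(C)C)cc(OC)c3o2)co1 | intermediate
12 | p-toluenesulfonylmethyl isocyanide (TosMIC) | [C-]#[N+]CS(=O)(=O)c1ccc(C)cc1 | starting material
13 | N-[2-(4-BF-furan-2-yl)-1-(p-toluenesulfonyl)ethenyl]formamide | O=CNC(=Cc1cc(-c2cc3cc(CCCO[Si](C(C)C)(C(C)C)C(C)C)cc(OC)c3o2)co1)S(=O)(=O)c1ccc(C)cc1 | intermediate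
14 | 2-(4-BF-furan-2-yl)acetonitrile | N#CCc1cc(-c2cc3cc(CCCO[Si](C(C)C)(C(C)C)C(C)C)cc(OC)c3o2)co1 | intermediate
15 | 2-(4-BF-furan-2-yl)acetic acid | OC(=O)Cc1cc(-c2cc3cc(CCCO[Si](C(C)C)(C(C)C)C(C)C)cc(OC)c3o2)co1 | intermediate
16 | (4S)-4-benzyl-1,3-oxazolidin-2-one | O=C1N[C@@H](Cc2ccccc2)CO1 | starting material
17 | 2-(4-BF-furan-2-yl)acetic pivalic anhydride | CC(C)(C)C(=O)OC(=O)Cc1cc(-c2cc3cc(CCCO[Si](C(C)C)(C(C)C)C(C)C)cc(OC)c3o2)co1 | intermediate
18 | (4S)-4-benzyl-3-[2-(4-BF-furan-2-yl)acetyl]-1,3-oxazolidin-2-one | O=C(Cc1cc(-c2cc3cc(CCCO[Si](C(C)C)(C(C)C)C(C)C)cc(OC)c3o2)co1)N1[C@@H](Cc2ccccc2)COC1=O | intermediate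
19 | 4-(benzyloxy)-3-methoxybenzaldehyde | COc1cc(C=O)ccc1OCc1ccccc1 | starting material
20 | dibutylboron (Z)-enolate of 18 | CCCCB(CCCC)O/C(=C\c1cc(-c2cc3cc(CCCO[Si](C(C)C)(C(C)C)C(C)C)cc(OC)c3o2)co1)N1[C@@H](Cc2ccccc2)COC1=O | intermediate
21 | O-dibutylboryl aldolate of 22 | COc1cc([C@@H](OB(CCCC)CCCC)[C@H](c2cc(-c3cc4cc(CCCO[Si](C(C)C)(C(C)C)C(C)C)cc(OC)c4o3)co2)C(=O)N2[C@@H](Cc3ccccc3)COC2=O)ccc1OCc1ccccc1 | intermediate
22 | (4S)-4-benzyl-3-[(2R,3S)-3-Ar-2-(4-BF-furan-2-yl)-3-hydroxypropanoyl]-1,3-oxazolidin-2-one | COc1cc([C@@H](O)[C@H](c2cc(-c3cc4cc(CCCO[Si](C(C)C)(C(C)C)C(C)C)cc(OC)c4o3)co2)C(=O)N2[C@@H](Cc3ccccc3)COC2=O)ccc1OCc1ccccc1 | intermediate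
23 | (1S,2R)-1-Ar-2-(4-BF-furan-2-yl)propane-1,3-diol | COc1cc([C@@H](O)[C@H](c2cc(-c3cc4cc(CCCO[Si](C(C)C)(C(C)C)C(C)C)cc(OC)c4o3)co2)CO)ccc1OCc1ccccc1 | intermediate
24 | (1S,2R)-1-Ar-2-(4-BF-furan-2-yl)-3-(triisopropylsilyloxy)propan-1-ol | COc1cc([C@@H](O)[C@H](c2cc(-c3cc4cc(CCCO[Si](C(C)C)(C(C)C)C(C)C)cc(OC)c4o3)co2)CO[Si](C(C)C)(C(C)C)C(C)C)ccc1OCc1ccccc1 | intermediate
25 | trichloroethylene | ClC=C(Cl)Cl | starting material
26 | (E)-1,2-dichlorovinyl ether of 24 | COc1cc([C@@H](O/C(Cl)=C\Cl)[C@H](c2cc(-c3cc4cc(CCCO[Si](C(C)C)(C(C)C)C(C)C)cc(OC)c4o3)co2)CO[Si](C(C)C)(C(C)C)C(C)C)ccc1OCc1ccccc1 | intermediate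
27 | chloroethynyl ether of 24 | COc1cc([C@@H](OC#CCl)[C@H](c2cc(-c3cc4cc(CCCO[Si](C(C)C)(C(C)C)C(C)C)cc(OC)c4o3)co2)CO[Si](C(C)C)(C(C)C)C(C)C)ccc1OCc1ccccc1 | intermediate
28 | lithioethynyl ether of 24 | COc1cc([C@@H](OC#C[Li])[C@H](c2cc(-c3cc4cc(CCCO[Si](C(C)C)(C(C)C)C(C)C)cc(OC)c4o3)co2)CO[Si](C(C)C)(C(C)C)C(C)C)ccc1OCc1ccccc1 | intermediate
29 | 2-[(1S,2R)-1-Ar-1-(ethynyloxy)-3-(triisopropylsilyloxy)propan-2-yl]-4-BF-furan | COc1cc([C@@H](OC#C)[C@H](c2cc(-c3cc4cc(CCCO[Si](C(C)C)(C(C)C)C(C)C)cc(OC)c4o3)co2)CO[Si](C(C)C)(C(C)C)C(C)C)ccc1OCc1ccccc1 | intermediate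
30 | oxepine valence isomer of 31 (2,3-dihydrofuro[2,3-c]oxepine with Ar on C2, CH2OTIPS on C3 and BF on the oxepine carbon that becomes C5) | COc1cc([C@H]2OC3=COC=C(c4cc5cc(CCCO[Si](C(C)C)(C(C)C)C(C)C)cc(OC)c5o4)C=C3[C@@H]2CO[Si](C(C)C)(C(C)C)C(C)C)ccc1OCc1ccccc1 | intermediate
31 | (2S,3R)-2-Ar-5-BF-6,7-epoxy-3-[(triisopropylsilyloxy)methyl]-2,3,6,7-tetrahydro-1-benzofuran (arene oxide) | COc1cc([C@H]2OC3=C(C=C(c4cc5cc(CCCO[Si](C(C)C)(C(C)C)C(C)C)cc(OC)c5o4)C4OC34)[C@@H]2CO[Si](C(C)C)(C(C)C)C(C)C)ccc1OCc1ccccc1 | intermediate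
32 | (2S,3R)-2-Ar-5-BF-3-[(triisopropylsilyloxy)methyl]-2,3-dihydro-1-benzofuran-7-ol | COc1cc([C@H]2Oc3c(O)cc(-c4cc5cc(CCCO[Si](C(C)C)(C(C)C)C(C)C)cc(OC)c5o4)cc3[C@@H]2CO[Si](C(C)C)(C(C)C)C(C)C)ccc1OCc1ccccc1 | intermediate
33 | (2S,3R)-2-Ar-5-BF-7-methoxy-3-[(triisopropylsilyloxy)methyl]-2,3-dihydro-1-benzofuran | COc1cc([C@H]2Oc3c(OC)cc(-c4cc5cc(CCCO[Si](C(C)C)(C(C)C)C(C)C)cc(OC)c5o4)cc3[C@@H]2CO[Si](C(C)C)(C(C)C)C(C)C)ccc1OCc1ccccc1 | intermediate
34 | [(2S,3R)-2-Ar-5-[5-(3-hydroxypropyl)-7-methoxy-1-benzofuran-2-yl]-7-methoxy-2,3-dihydro-1-benzofuran-3-yl]methanol | COc1cc([C@H]2Oc3c(OC)cc(-c4cc5cc(CCCO)cc(OC)c5o4)cc3[C@@H]2CO)ccc1OCc1ccccc1 | intermediate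
35 | 4-[(2S,3R)-3-(hydroxymethyl)-5-[5-(3-hydroxypropyl)-7-methoxy-1-benzofuran-2-yl]-7-methoxy-2,3-dihydro-1-benzofuran-2-yl]-2-methoxyphenol | COc1cc([C@H]2Oc3c(OC)cc(-c4cc5cc(CCCO)cc(OC)c5o4)cc3[C@@H]2CO)ccc1O | target

**Step count.** Total: 16 steps. Longest linear sequence: 15 steps (eugenol 4 to 35 through steps 2 to 16).

**Steps most likely to fail**

1. Step 13. Ionisation of the electron-rich benzylic C–O bond, a [3,3] shift or hydration of the ynol ether may outpace attack by the furan, or the dialkoxyphenyl ring may compete as the nucleophile. The fallback takes ring A from a preformed benzene ring, closes the dihydrofuran ring by benzylic etherification and builds the benzofuran last. It sets out from 19 (with 16, 2 and 7 as the other route compounds) and returns at 34. Commercial 5-bromo-2-hydroxy-3-methoxybenzaldehyde F1 would be converted with MOMCl and i-Pr2NEt to its methoxymethyl ether F2. This would be homologated as in steps 6 and 7 to the arylacetonitrile F3 and the arylacetic acid F4, and loaded on 16 as in step 8 to give the imide F5. The boron syn-aldol of F5 with 19 (as in step 9) should give the aldol adduct F6, and LiBH4 the diol F7. HCl in MeOH would then remove the methoxymethyl group and close the ring through the alkoxybenzyl cation to the 2,3-trans bromodihydrobenzofuran F8, C3 being fixed by the aldol and C2 settling trans to it. Sonogashira coupling of F8 with 2 (PdCl2(PPh3)2, CuI, Et3N, 70 °C) would give the silylalkyne F9. The fluoride-triggered heteroannulation of step 4 with iodophenol 7 would turn F9 into 34, which goes on to step 16.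

2. Step 12. Silyl transfer to the potassium alkoxide, elimination, or loss of the sensitive ynol ether during work-up may occur. The fallback avoids any alkoxide; it sets out from 24 and returns at 29. Alcohol 24 would be formylated with acetic formic anhydride and pyridine at 0 °C to the formate ester F10. Wittig-type dichloromethylenation of the formate carbonyl (PPh3, CCl4, THF, 60 °C) would give the 2,2-dichlorovinyl ether F11. Treatment of F11 with n-BuLi (2.2 equiv, THF, −78 °C) and a methanol quench would give 29 by elimination and chlorine–lithium exchange.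

3. Step 6. Oxazole formation or base-induced degradation of the furaldehyde may compete with nitrile formation. The fallback sets out from 11 and returns at 15, bypassing 14. Wittig reaction of 11 with the ylide from (methoxymethyl)triphenylphosphonium chloride and KN(SiMe3)2 would give the methyl enol ether F12. Mild hydrolysis (dilute HCl, THF, rt) would give the furylacetaldehyde F13, used at once. Pinnick oxidation of F13 (NaClO2, NaH2PO4, 2-methyl-2-butene, t-BuOH/H2O) would give acid 15.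

**Further compounds**

F1 | step 13 | 5-bromo-2-hydroxy-3-methoxybenzaldehyde | COc1cc(Br)cc(C=O)c1O
F2 | step 13 | 5-bromo-3-methoxy-2-(methoxymethoxy)benzaldehyde | COCOc1c(OC)cc(Br)cc1C=O
F3 | step 13 | 2-[5-bromo-3-methoxy-2-(methoxymethoxy)phenyl]acetonitrile | COCOc1c(OC)cc(Br)cc1CC#N
F4 | step 13 | 2-[5-bromo-3-methoxy-2-(methoxymethoxy)phenyl]acetic acid | COCOc1c(OC)cc(Br)cc1CC(=O)O
F5 | step 13 | (4S)-4-benzyl-3-{2-[5-bromo-3-methoxy-2-(methoxymethoxy)phenyl]acetyl}-1,3-oxazolidin-2-one | COCOc1c(OC)cc(Br)cc1CC(=O)N1[C@@H](Cc2ccccc2)COC1=O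
F6 | step 13 | (4S)-4-benzyl-3-{(2S,3S)-3-[4-(benzyloxy)-3-methoxyphenyl]-2-[5-bromo-3-methoxy-2-(methoxymethoxy)phenyl]-3-hydroxypropanoyl}-1,3-oxazolidin-2-one | COc1cc([C@@H](O)[C@H](c2cc(Br)cc(OC)c2OCOC)C(=O)N2[C@@H](Cc3ccccc3)COC2=O)ccc1OCc1ccccc1
F7 | step 13 | (1S,2R)-1-[4-(benzyloxy)-3-methoxyphenyl]-2-[5-bromo-3-methoxy-2-(methoxymethoxy)phenyl]propane-1,3-diol | COc1cc([C@@H](O)[C@H](c2cc(Br)cc(OC)c2OCOC)CO)ccc1OCc1ccccc1
F8 | step 13 | [(2S,3R)-2-[4-(benzyloxy)-3-methoxyphenyl]-5-bromo-7-methoxy-2,3-dihydro-1-benzofuran-3-yl]methanol | COc1cc([C@H]2Oc3c(OC)cc(Br)cc3[C@@H]2CO)ccc1OCc1ccccc1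
F9 | step 13 | [(2S,3R)-2-[4-(benzyloxy)-3-methoxyphenyl]-7-methoxy-5-[(trimethylsilyl)ethynyl]-2,3-dihydro-1-benzofuran-3-yl]methanol | COc1cc([C@H]2Oc3c(OC)cc(C#C[Si](C)(C)C)cc3[C@@H]2CO)ccc1OCc1ccccc1
F10 | step 12 | (1S,2R)-1-Ar-2-(4-BF-furan-2-yl)-3-(triisopropylsilyloxy)propyl formate | COc1cc([C@@H](OC=O)[C@H](c2cc(-c3cc4cc(CCCO[Si](C(C)C)(C(C)C)C(C)C)cc(OC)c4o3)co2)CO[Si](C(C)C)(C(C)C)C(C)C)ccc1OCc1ccccc1
F11 | step 12 | 2-[(1S,2R)-1-Ar-1-(2,2-dichloroethenyloxy)-3-(triisopropylsilyloxy)propan-2-yl]-4-BF-furan | COc1cc([C@@H](OC=C(Cl)Cl)[C@H](c2cc(-c3cc4cc(CCCO[Si](C(C)C)(C(C)C)C(C)C)cc(OC)c4o3)co2)CO[Si](C(C)C)(C(C)C)C(C)C)ccc1OCc1ccccc1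
F12 | step 6 | 2-(2-methoxyethenyl)-4-BF-furan (E/Z mixture) | COC=Cc1cc(-c2cc3cc(CCCO[Si](C(C)C)(C(C)C)C(C)C)cc(OC)c3o2)co1
F13 | step 6 | 2-(4-BF-furan-2-yl)acetaldehyde | O=CCc1cc(-c2cc3cc(CCCO[Si](C(C)C)(C(C)C)C(C)C)cc(OC)c3o2)co1
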